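## Retrosynthetic overview

1. Target ⇐ oxazaborolidine-controlled 1,2-reduction of an α′-bromo spiro dienone (sets C3–OH trans to Br) ⇐ face-selective α′-bromination of the spiro dienone (sets C4–Br).
2. Spiro dienone ⇐ methyl addition and carbonyl transposition (Stork–Danheiser) on a spirocyclic vinylogous ester.
3. Spirocyclic vinylogous ester ⇐ chiral Brønsted acid catalysed Diels–Alder reaction of an exo-methylene dimedone enol ether with 2-bromo-3-methylbuta-1,3-diene; this one step makes the quaternary spiro centre, ring B and the vinyl bromide.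
4. Ring order: ring A (the oxygenated ring) is bought as a dimedone enol ether; ring B (the bromocyclohexene) is formed second, by the cycloaddition.

Assumption: both starting materials are catalogue chemicals, catalysts are not counted as steps, and the acid in step 3 is whichever antipode opens the Re face (fixed by the first ee assay).

## Route

Step 1
Reactants: 1 2-methylbut-1-en-3-yne
Product: 3 2-bromo-3-methylbuta-1,3-diene, via allenic bromide 2 (not isolated)
Conditions: 48% aq HBr (1.1 equiv), CuBr (10 mol %), NH4Br, 0 → 20 °C; distil over hydroquinone, store at −20 °C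
Reagents that add atoms: hydrogen bromide, Br
Why: CuBr-catalysed 1,4-hydrobromination of the conjugated enyne gives the allenic bromide, whose 1,3-bromide shift gives the conjugated 2-bromodiene (bromoprene-type hydrohalogenation of a vinylacetylene); no stereocentre is formed.

Step 2
Reactants: 4 3-ethoxy-5,5-dimethylcyclohex-2-en-1-one
Product: 7 3-ethoxy-5,5-dimethyl-6-methylidenecyclohex-2-en-1-one, via Mannich base 5 (not isolated), via trimethylammonium iodide 6 (not isolated)
Conditions: LiN(i-Pr)2, THF, −78 °C; [CH2=NMe2]I, −78 → 0 °C; then MeI, CH2Cl2, 25 °C; then sat. aq NaHCO3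
Reagents that add atoms: N,N-dimethylmethyleneiminium iodide (Eschenmoser's salt), C=[N+](C)C.[I-]
Why: kinetic α′-lithiation at C6, Mannich reaction and β-elimination of the quaternised amine give the exocyclic enone (Eschenmoser methylenation), which cannot isomerise into the ring because C5 is quaternary; no stereocentre is formed.

Step 3
Reactants: 7 3-ethoxy-5,5-dimethyl-6-methylidenecyclohex-2-en-1-one; 3 2-bromo-3-methylbuta-1,3-diene
Product: 8 (6R)-8-bromo-3-ethoxy-5,5,9-trimethylspiro[5.5]undeca-2,8-dien-1-one
Conditions: IDPi acid [imidodiphosphorimidate from two homochiral 3,3'-diaryl-BINOL units, N-SO2C6F5 on both phosphorus atoms] (5 mol %, the enantiomer that delivers the (6R) spiro centre), 3 (3 equiv), CHCl3, 4 Å MS, −20 °C, 72 h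
Reagents that add atoms: none
Why: Proposed new method: the strongly acidic, confined IDPi protonates the vinylogous-ester carbonyl of 7 to a chiral contact ion pair whose exocyclic CH2 is the electrophilic terminus; the diene CH2 next to C–Me bonds there first (largest HOMO coefficient, positive charge building on the methyl-bearing and not the bromine-bearing carbon), and the second bond closes on the Re face of C6 inside the catalyst pocket, giving the 9-methyl/8-bromo regioisomer and the (6R) spiro centre in one asynchronous [4+2] event; the closest known reaction type is the IDPi-catalysed enantioselective spirocyclising Diels–Alder reaction of exocyclic enones with isoprene-type alkyl dienes, which has not been shown for a 2-halodiene or with this regiochemical question.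

Step 4
Reactants: 8 (6R)-8-bromo-3-ethoxy-5,5,9-trimethylspiro[5.5]undeca-2,8-dien-1-one
Product: 10 (6R)-8-bromo-1,5,5,9-tetramethylspiro[5.5]undeca-1,8-dien-3-one, via tertiary carbinol 9 (not isolated)
Conditions: MeLi, CeCl3 (anhydrous), THF, −78 °C; then 1 M aq HCl, 25 °C
Reagents that add atoms: methyllithium, [Li]C
Why: the organocerium reagent adds 1,2 to the hindered vinylogous-ester carbonyl without touching the vinyl bromide, and acid hydrolysis of the enol ether with loss of water transposes the carbonyl (Stork–Danheiser sequence); the spiro centre is not involved.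

Step 5
Reactants: 10 (6R)-8-bromo-1,5,5,9-tetramethylspiro[5.5]undeca-1,8-dien-3-one
Product: 12 (4S,6S)-4,8-dibromo-1,5,5,9-tetramethylspiro[5.5]undeca-1,8-dien-3-one, via silyl dienol ether 11 (not isolated)
Conditions: LiN(i-Pr)2, THF, −78 °C; Me3SiCl, −78 → 0 °C; then NBS, THF, −78 → 0 °C
Reagents that add atoms: N-bromosuccinimide, O=C1CCC(=O)N1Br
Why: kinetic α′-deprotonation (as for isophorone) and bromination of the cross-conjugated silyl dienol ether put Br on C4; Br+ is expected to enter anti to the pseudoaxial ring-B methylene C11 (the 1-methyl group leans toward C7 to avoid the axial hydrogen on C10), which gives the equatorial bromide cis to C7, that is (4S); the spiro descriptor switches from R to S only through a CIP priority change.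

Step 6
Reactants: 12 (4S,6S)-4,8-dibromo-1,5,5,9-tetramethylspiro[5.5]undeca-1,8-dien-3-one
Product: 13 (3S,4S,6S)-4,8-dibromo-1,5,5,9-tetramethylspiro[5.5]undeca-1,8-dien-3-ol
Conditions: (R)-2-methyl-CBS-oxazaborolidine (20 mol %), catecholborane, toluene, −78 °C; MeOH, then pH 7 buffer
Reagents that add atoms: none
Why: Corey–Bakshi–Shibata reduction: with the brominated C4 (flanked by the quaternary C5) as the large group and the vinylic C2–H as the small one, the (R)-catalyst delivers hydride to the face that gives the (3S) carbinol, OH trans to Br (same sense as (R)-catalyst giving (S)-1-phenylethanol); reduction is 1,2-selective and both C–Br bonds survive.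

## Compound list

1 | 2-methylbut-1-en-3-yne | C=C(C)C#C | starting material
2 | 4-bromo-3-methylbuta-1,2-diene | C=C=C(C)CBr | intermediate
3 | 2-bromo-3-methylbuta-1,3-diene | C=C(C)C(Br)=C | intermediate
4 | 3-ethoxy-5,5-dimethylcyclohex-2-en-1-one (dimedone ethyl enol ether) | CCOC1=CC(=O)CC(C)(C)C1 | starting material
5 | 6-[(dimethylamino)methyl]-3-ethoxy-5,5-dimethylcyclohex-2-en-1-one (racemic) | CCOC1=CC(=O)C(CN(C)C)C(C)(C)C1 | intermediate
6 | [(4-ethoxy-6,6-dimethyl-2-oxocyclohex-3-en-1-yl)methyl]trimethylammonium iodide (racemic) | CCOC1=CC(=O)C(C[N+](C)(C)C)C(C)(C)C1.[I-] | intermediate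
7 | 3-ethoxy-5,5-dimethyl-6-methylidenecyclohex-2-en-1-one | CCOC1=CC(=O)C(=C)C(C)(C)C1 | intermediate
8 | (6R)-8-bromo-3-ethoxy-5,5,9-trimethylspiro[5.5]undeca-2,8-dien-1-one | O=C1C=C(OCC)CC(C)(C)[C@]12CCC(C)=C(Br)C2 | intermediate
9 | (6R)-8-bromo-3-ethoxy-1,5,5,9-tetramethylspiro[5.5]undeca-2,8-dien-1-ol (mixture of C1 epimers) | CC1(O)C=C(OCC)CC(C)(C)[C@]12CCC(C)=C(Br)C2 | intermediate
10 | (6R)-8-bromo-1,5,5,9-tetramethylspiro[5.5]undeca-1,8-dien-3-one | CC1=CC(=O)CC(C)(C)[C@]12CCC(C)=C(Br)C2 | intermediate
11 | {[(6S)-8-bromo-1,5,5,9-tetramethylspiro[5.5]undeca-1,3,8-trien-3-yl]oxy}trimethylsilane | CC1=CC(O[Si](C)(C)C)=CC(C)(C)[C@]12CCC(C)=C(Br)C2 | intermediate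
12 | (4S,6S)-4,8-dibromo-1,5,5,9-tetramethylspiro[5.5]undeca-1,8-dien-3-one | CC1=CC(=O)[C@@H](Br)C(C)(C)[C@]12CCC(C)=C(Br)C2 | intermediate
13 | (3S,4S,6S)-4,8-dibromo-1,5,5,9-tetramethylspiro[5.5]undeca-1,8-dien-3-ol | CC1=C[C@H](O)[C@@H](Br)C(C)(C)[C@]12CCC(C)=C(Br)C2 | target

## Step count and risks

Total step count: 6. Longest linear sequence: 5 steps (steps 2–6 from 4; equally steps 1 and 3–6 from 1).

**Step 3 (proposed new cycloaddition).** The bromodiene is less nucleophilic than isoprene, the dienophile is a deactivated vinylogous ester, and methyl-over-bromine regiocontrol and the facial sense are untested.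
The fallback sets out from 7 and comes back at 8.
- Compound 7 is taken through the same acid-catalysed cycloaddition (IDPi of the required handedness) with isoprene, a 2-alkyl diene of the type for which this catalysis is established, to give (6R)-3-ethoxy-5,5,9-trimethylspiro[5.5]undeca-2,8-dien-1-one F1.
- The trisubstituted ring-B alkene is hydroborated and oxidised (BH3·SMe2, THF, 0 °C; NaBO3·4H2O) to (6R)-3-ethoxy-8-hydroxy-5,5,9-trimethylspiro[5.5]undec-2-en-1-one F2 (8,9-trans; the mixture at C8/C9 does not matter).
- Dess–Martin oxidation gives (6R)-3-ethoxy-5,5,9-trimethylspiro[5.5]undec-2-ene-1,8-dione F3.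
- The C8 ketone is converted into the more substituted vinyl bromide with (PhO)3P/Br2/Et3N (CH2Cl2, −60 °C → reflux), which is 8.

**Step 5 (C4 configuration).** Selectivity rests on a remote conformational bias of ring B, so the kinetic ratio of C4 epimers may be low.
The fallback sets out from 10 and comes back at 12; it replaces kinetic face selection by thermodynamic control with recycling.
- Bromination through the enol with PhNMe3Br3 (THF, 0 °C) gives 12 together with its C4 epimer (4R,6S)-4,8-dibromo-1,5,5,9-tetramethylspiro[5.5]undeca-1,8-dien-3-one F4.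
- C4 is enolisable but has no β-hydrogen (C5 is quaternary), so the mixture is equilibrated with catalytic DBU in CH2Cl2 toward the epimer with equatorial bromine.
- 12 is separated by chromatography and F4 is returned to the same equilibration.

**Step 6 (C3 configuration).** Axial hydride delivery runs past the axial C5 methyl, and which side of the ketone acts as the large group for the oxazaborolidine is not certain, so catalyst and substrate may be mismatched.
The fallback sets out from 12 and comes back at 13.
- i-Bu2AlH (CH2Cl2, −78 °C) delivers hydride equatorially, away from the axial C5 methyl, to give the cis-bromohydrin (3R,4S,6S)-4,8-dibromo-1,5,5,9-tetramethylspiro[5.5]undeca-1,8-dien-3-ol F5.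
- Mitsunobu inversion with chloroacetic acid (PPh3, DIAD, toluene, 0 → 25 °C) gives (3S,4S,6S)-4,8-dibromo-1,5,5,9-tetramethylspiro[5.5]undeca-1,8-dien-3-yl 2-chloroacetate F6.
- Brief methanolysis (catalytic K2CO3, MeOH, 0 °C, short contact so that the trans-bromohydrin does not close to an epoxide) gives 13.

## Further compounds

F1 | step 3 | (6R)-3-ethoxy-5,5,9-trimethylspiro[5.5]undeca-2,8-dien-1-one | O=C1C=C(OCC)CC(C)(C)[C@]12CCC(C)=CC2
F2 | step 3 | (6R)-3-ethoxy-8-hydroxy-5,5,9-trimethylspiro[5.5]undec-2-en-1-one (8,9-trans, mixture of diastereomers) | O=C1C=C(OCC)CC(C)(C)[C@]12CCC(C)C(O)C2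
F3 | step 3 | (6R)-3-ethoxy-5,5,9-trimethylspiro[5.5]undec-2-ene-1,8-dione (mixture of C9 epimers) | O=C1C=C(OCC)CC(C)(C)[C@]12CCC(C)C(=O)C2
F4 | step 5 | (4R,6S)-4,8-dibromo-1,5,5,9-tetramethylspiro[5.5]undeca-1,8-dien-3-one | CC1=CC(=O)[C@H](Br)C(C)(C)[C@]12CCC(C)=C(Br)C2
F5 | step 6 | (3R,4S,6S)-4,8-dibromo-1,5,5,9-tetramethylspiro[5.5]undeca-1,8-dien-3-ol | CC1=C[C@@H](O)[C@@H](Br)C(C)(C)[C@]12CCC(C)=C(Br)C2
F6 | step 6 | (3S,4S,6S)-4,8-dibromo-1,5,5,9-tetramethylspiro[5.5]undeca-1,8-dien-3-yl 2-chloroacetate | CC1=C[C@H](OC(=O)CCl)[C@@H](Br)C(C)(C)[C@]12CCC(C)=C(Br)C2
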